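**Plan**

1. Numbering (target ring carbons): C1 CH–O-senecioate, C2 CH2, C3 CH–O-isovalerate, C4 CMe2, C5 and C6 cyclobutane CH, C7 C=O, C8 =CH, C9 =C–Me, C10 cyclobutane CH, C11 C–Me.
2. Enabling feature: in the cyclobutane C5–C6–C11–C10 the 1,3-related CH carbons C6/C10 are spanned by the enone C7–C8–C9, and C5/C11 are tied by C1–C4 (seven-membered ring). Reconnecting C6–C10 gives a bicyclo[1.1.0]butane with a mirror plane through C5, C11 and C1–C4.
3. Retrosynthesis: cut the two ester C–O bonds; then C6–C7 and C9–C10 together (enone bridge leaves as a cyclopropenone); then C10–C11, C5–C10 and C6–C10 (carbene carbon); then C5=C6 (metathesis) and C2–C3 (aldol).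
4. Forward: aldol joins the chain; metathesis closes the seven-membered ring; dibromocarbene, then MeLi, close the cyclopropane and the bicyclobutane; the rhodium (3+3) annulation closes the enone ring; the esters come last.
5. Stereochemistry: C5, C6, C10, C11 from the catalyst's choice between the enantiotopic bridgeheads of the meso bicyclobutane; C3 from a reagent-controlled CBS reduction; C1 from anti-selective Evans–Tishchenko hydride delivery.

Key step: step 11

Assumptions: 1 and 2 are taken as catalogue compounds (each is otherwise one step from crotyl- or prenylmagnesium chloride), and the route is written for the ligand antipode that sends the acyl carbon to C6.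

**Route**

Step 1
Reactants: 1 3-methylpent-4-en-2-one; 2 2,2-dimethylbut-3-enal
Product: 4 6-hydroxy-3,7,7-trimethylnona-1,8-dien-4-one, via lithium 3-methylpenta-1,4-dien-2-olate 3 (not isolated)
Conditions: LiN(iPr)2 (1.05 equiv), THF, −78 °C, 1 added to base; then 2, −78 °C; AcOH, −78 °C
Reagents that add atoms: none
Why: Kinetic deprotonation at the CH3 group and crossed lithium aldol addition to a non-enolisable aldehyde; C3 forms without control and, like the racemic C11 centre of 1, is erased later (C3 by oxidation in step 8, C11 on becoming the quaternary wing carbon), so all stereoisomers converge.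

Step 2
Reactants: 4 6-hydroxy-3,7,7-trimethylnona-1,8-dien-4-one
Product: 5 6-[(tert-butyldimethylsilyl)oxy]-3,7,7-trimethylnona-1,8-dien-4-one
Conditions: TBSOTf, 2,6-lutidine, CH2Cl2, −78 → 0 °C
Reagents that add atoms: tert-butyldimethylsilyl trifluoromethanesulfonate, CC(C)(C)[Si](C)(C)OS(=O)(=O)C(F)(F)F
Why: Silyl triflate silylation of a hindered neopentyl-type secondary alcohol; the weak base should neither move the β,γ-alkene into conjugation nor cause β-elimination.

Step 3
Reactants: 5 6-[(tert-butyldimethylsilyl)oxy]-3,7,7-trimethylnona-1,8-dien-4-one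
Product: 6 2-(but-3-en-2-yl)-2-{2-[(tert-butyldimethylsilyl)oxy]-3,3-dimethylpent-4-en-1-yl}-1,3-dioxolane
Conditions: (TMSOCH2)2, TMSOTf (5 mol%), CH2Cl2, −78 → −20 °C; pyridine quench
Reagents that add atoms: 1,2-bis(trimethylsilyloxy)ethane, C[Si](C)(C)OCCO[Si](C)(C)C
Why: Noyori ketalisation at low temperature without protic acid masks the C1 ketone without alkene migration or loss of the silyl ether; this sets the C1/C3 differentiation used in the end-game.

Step 4
Reactants: 6 2-(but-3-en-2-yl)-2-{2-[(tert-butyldimethylsilyl)oxy]-3,3-dimethylpent-4-en-1-yl}-1,3-dioxolane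
Product: 7 tert-butyldimethyl[(6,9,9-trimethyl-1,4-dioxaspiro[4.6]undec-7-en-10-yl)oxy]silane
Conditions: second-generation Grubbs catalyst RuCl2(=CHPh)(H2IMes)(PCy3) (5 mol%), CH2Cl2 (5 mM), 40 °C
Reagents that add atoms: none
Why: Ring-closing olefin metathesis of the two vinyl groups gives the cis C5=C6 bond of the seven-membered ring, helped by the gem-dimethyl and ketal substituents (Thorpe–Ingold effect).

Step 5
Reactants: 7 tert-butyldimethyl[(6,9,9-trimethyl-1,4-dioxaspiro[4.6]undec-7-en-10-yl)oxy]silane
Product: 8 tert-butyl[(8′,8′-dibromo-2′,6′,6′-trimethylspiro[1,3-dioxolane-2,3′-bicyclo[5.1.0]octan]-5′-yl)oxy]dimethylsilane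
Conditions: CHBr3 (3 equiv), 50% aq NaOH, BnEt3NCl (5 mol%), CH2Cl2, 0 → 23 °C
Reagents that add atoms: bromoform, BrC(Br)Br
Why: Makosza phase-transfer dibromocarbene [2+1] addition to the cis alkene; attack anti to the C11 methyl group places the CBr2 carbon (C10) syn to C11–H, as step 6 requires (either C3 epimer serves).

Step 6
Reactants: 8 tert-butyl[(8′,8′-dibromo-2′,6′,6′-trimethylspiro[1,3-dioxolane-2,3′-bicyclo[5.1.0]octan]-5′-yl)oxy]dimethylsilane
Product: 10 tert-butyldimethyl[(2′,6′,6′-trimethylspiro[1,3-dioxolane-2,3′-tricyclo[5.1.0.0(2,8)]octan]-5′-yl)oxy]silane, via bromolithio carbenoid 9 (not isolated)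
Conditions: MeLi (1.2 equiv), Et2O, −78 → 0 °C
Reagents that add atoms: none
Why: Moore–Skattebøl bicyclobutane synthesis: Br/Li exchange gives the cyclopropylidene carbenoid, whose 1,3-insertion into the tertiary C11–H held syn to it forms C10–C11 with retention; no oxygen-activated C–H lies within 1,5 reach and the C2 hydrogens are deactivated by three β-oxygens, so this should be the favoured C–H insertion, ring opening to the cyclic allene being the competing path.

Step 7
Reactants: 10 tert-butyldimethyl[(2′,6′,6′-trimethylspiro[1,3-dioxolane-2,3′-tricyclo[5.1.0.0(2,8)]octan]-5′-yl)oxy]silane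
Product: 11 2′,6′,6′-trimethylspiro[1,3-dioxolane-2,3′-tricyclo[5.1.0.0(2,8)]octan]-5′-ol
Conditions: Bu4NF (2 equiv), THF, 45 °C
Reagents that add atoms: none
Why: Fluoride cleavage of the silyl ether; the bicyclobutane tolerates fluoride and base.

Step 8
Reactants: 11 2′,6′,6′-trimethylspiro[1,3-dioxolane-2,3′-tricyclo[5.1.0.0(2,8)]octan]-5′-ol
Product: 12 2′,6′,6′-trimethylspiro[1,3-dioxolane-2,3′-tricyclo[5.1.0.0(2,8)]octan]-5′-one (meso)
Conditions: SO3·pyridine (3 equiv), DMSO, iPr2NEt, CH2Cl2, 0 °C
Reagents that add atoms: none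
Why: Parikh–Doering oxidation under buffered, non-acidic conditions spares the acid- and electrophile-sensitive bicyclobutane; removing the only stereogenic centre makes the precursor meso.

Step 9
Reactants: 13 trimethyl(prop-1-yn-1-yl)silane
Product: 14 (3,3-difluoro-2-methylcycloprop-1-en-1-yl)trimethylsilane
Conditions: TMSCF3 (2 equiv), NaI (0.3 equiv), THF, 110 °C, sealed tube
Reagents that add atoms: (trifluoromethyl)trimethylsilane, C[Si](C)(C)C(F)(F)F
Why: [2+1] cycloaddition of difluorocarbene (Ruppert–Prakash reagent, iodide initiation) to the silyl alkyne, the standard entry to 3,3-difluorocyclopropenes.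

Step 10
Reactants: 14 (3,3-difluoro-2-methylcycloprop-1-en-1-yl)trimethylsilane
Product: 15 2-methyl-3-(trimethylsilyl)cycloprop-2-en-1-one
Conditions: H2O, SiO2, CH2Cl2, 0 → 23 °C
Reagents that add atoms: water, O
Why: Hydrolysis of the gem-difluorocyclopropene via the fluorocyclopropenylium ion unveils the cyclopropenone; neutral moist silica should keep the C–Si bond.

Step 11
Reactants: 12 meso keto-ketal bicyclobutane; 15 2-methyl-3-(trimethylsilyl)cycloprop-2-en-1-one
Product: 16 tricyclic 8-(trimethylsilyl) enone with C1 as 1,3-dioxolane and C3 as ketone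
Conditions: [Rh(cod)Cl]2 (2.5 mol%), DTBM-SEGPHOS (6 mol%) of the hand that gives the drawn configuration, 15 (1.5 equiv), toluene, 40 °C; 12 added over 3 h
Reagents that add atoms: none
Why: Proposed new method: monovalent rhodium inserts into the acyl–C(Me) bond of 15 to give a rhodacyclobutenone, the p-rich central C6–C10 σ-bond of 12 inserts into the Rh–acyl bond (C6–C7 forms, rhodium moves to C10) and C(sp2)–C(sp3) reductive elimination forms C9–C10, both strained rings supplying the driving force. The closest known reactions are the rhodium-catalysed (3+2) cycloaddition of cyclopropenones with alkynes (same C–C activation) and the formal (3+3) cycloadditions of bicyclo[1.1.0]butanes that give bicyclo[3.1.1]heptanes. The enone ring C5–C6–C7–C8–C9–C10 closes by addition of the three-carbon unit across a σ-bond, a strain-release (3+3) annulation (insertion, then reductive elimination). C5, C6, C10 and C11 become stereogenic together: their relative configuration is dictated by the cage, since the new bridge can only lie on the face opposite the C1–C4 tether, and their absolute configuration by which enantiotopic bridgehead receives the acyl carbon, decided by the chiral bisphosphine on rhodium. Regioselective C–C activation is needed and is secured by the trimethylsilyl group, which shields the acyl–C8 bond so that rhodium enters on the methyl side and silicon ends at C8; bridgehead discrimination is eased by the two equivalent, unhindered CH bridgeheads and the mirror plane of 12. Slow addition of 12 to the pre-formed rhodacycle should limit rhodium-induced isomerisation of the bicyclobutane.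

Step 12
Reactants: 16 tricyclic 8-(trimethylsilyl) enone keto-ketal
Product: 17 tricyclic enone (C7=O, C8=C9–Me) with C1 as 1,3-dioxolane and C3 as ketone
Conditions: Bu4NF (1.2 equiv), THF/H2O (20:1), 0 → 23 °C
Reagents that add atoms: none
Why: Fluoride-induced protodesilylation of the α-silyl enone (the C8 carbanion is stabilised inductively by the adjacent carbonyl), as used to remove trimethylsilyl from Pauson–Khand α-silyl cyclopentenones; no stereocentre is touched.

Step 13
Reactants: 17 tricyclic enone keto-ketal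
Product: 18 (3R)-3,7-diol (C7 epimers) with C1 as 1,3-dioxolane
Conditions: (S)-1-methyl-3,3-diphenyltetrahydro-1H,3H-pyrrolo[1,2-c][1,3,2]oxazaborole ((S)-Me-CBS, 0.3 equiv), BH3·SMe2 (2.5 equiv), THF, −30 → 0 °C; MeOH
Reagents that add atoms: none
Why: Corey–Bakshi–Shibata reduction: the oxazaborolidine distinguishes quaternary C4 from the C2 methylene and should give the (3R) carbinol under reagent control, the cage offering almost no facial bias; the enone carbonyl is reduced as well, which step 14 reverses.

Step 14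
Reactants: 18 (3R)-3,7-diol
Product: 19 (3R)-3-hydroxy enone with C1 as 1,3-dioxolane
Conditions: MnO2 (20 equiv), CH2Cl2, 23 °C
Reagents that add atoms: none
Why: MnO2 oxidises only the allylic C7 alcohol back to the enone and leaves the saturated C3 carbinol.

Step 15
Reactants: 19 (3R)-3-hydroxy enone ketal
Product: 20 (3R)-3-hydroxy-1,7-dione
Conditions: 1 M HCl, THF, 23 °C
Reagents that add atoms: water, O
Why: Acid-catalysed ketal hydrolysis; dilute acid at room temperature should stay below the threshold for dehydration of the β-hydroxy ketone.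

Step 16
Reactants: 20 (3R)-3-hydroxy-1,7-dione
Product: 21 (1R,3R)-1-hydroxy-3-(3-methylbutanoyloxy) enone
Conditions: SmI2 (0.3 equiv), 3-methylbutanal (6 equiv), THF, −10 °C
Reagents that add atoms: 3-methylbutanal, CC(C)CC=O
Why: Evans–Tishchenko reaction: the samarium-bound hemiacetal of the C3 alcohol and the aldehyde delivers hydride intramolecularly to the face of the C1 ketone syn to the C3 oxygen, setting C1 (R) anti to C3 and leaving the acyl group as the C3 isovalerate.

Step 17
Reactants: 21 (1R,3R)-1-hydroxy-3-(3-methylbutanoyloxy) enone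
Product: 22 target (CNP0335239.1)
Conditions: 3-methylbut-2-enoyl chloride (2 equiv), pyridine, DMAP (0.2 equiv), CH2Cl2, 0 → 23 °C
Reagents that add atoms: 3-methylbut-2-enoyl chloride, CC(C)=CC(Cl)=O
Why: DMAP-catalysed acylation of the hindered C1 alcohol; pyridine as the only stoichiometric base limits deconjugation of the senecioyl group via its vinylketene.

**Compound list**

1 | 3-methylpent-4-en-2-one (racemic) | CC(=O)C(C)C=C | starting material
2 | 2,2-dimethylbut-3-enal | O=CC(C)(C)C=C | starting material
3 | lithium 3-methylpenta-1,4-dien-2-olate | [Li]OC(=C)C(C)C=C | intermediate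
4 | 6-hydroxy-3,7,7-trimethylnona-1,8-dien-4-one (racemic, both diastereomers) | C=CC(C)C(=O)CC(O)C(C)(C)C=C | intermediate
5 | 6-[(tert-butyldimethylsilyl)oxy]-3,7,7-trimethylnona-1,8-dien-4-one (same isomer mixture) | C=CC(C)C(=O)CC(O[Si](C)(C)C(C)(C)C)C(C)(C)C=C | intermediate
6 | 2-(but-3-en-2-yl)-2-{2-[(tert-butyldimethylsilyl)oxy]-3,3-dimethylpent-4-en-1-yl}-1,3-dioxolane (same isomer mixture) | C=CC(C)C1(OCCO1)CC(O[Si](C)(C)C(C)(C)C)C(C)(C)C=C | intermediate
7 | tert-butyldimethyl[(6,9,9-trimethyl-1,4-dioxaspiro[4.6]undec-7-en-10-yl)oxy]silane (racemic, both diastereomers) | CC1C=CC(C)(C)C(O[Si](C)(C)C(C)(C)C)CC12OCCO2 | intermediate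
8 | tert-butyl[(8′,8′-dibromo-2′,6′,6′-trimethylspiro[1,3-dioxolane-2,3′-bicyclo[5.1.0]octan]-5′-yl)oxy]dimethylsilane, CBr2 syn to H-2′ (racemic, both C5′ epimers; one enantiomer drawn) | C[C@H]1[C@H]2[C@H](C2(Br)Br)C(C)(C)C(O[Si](C)(C)C(C)(C)C)CC13OCCO3 | intermediate
9 | 8′-bromo-8′-lithio carbenoid derived from 8 | C[C@H]1[C@H]2[C@H](C2([Li])Br)C(C)(C)C(O[Si](C)(C)C(C)(C)C)CC13OCCO3 | intermediate
10 | tert-butyldimethyl[(2′,6′,6′-trimethylspiro[1,3-dioxolane-2,3′-tricyclo[5.1.0.0(2,8)]octan]-5′-yl)oxy]silane (racemic at C5′; four-carbon bridge endo on both wings) | C[C@]12[C@@H]3[C@H]1[C@@H]3C(C)(C)C(O[Si](C)(C)C(C)(C)C)CC25OCCO5 | intermediate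
11 | 2′,6′,6′-trimethylspiro[1,3-dioxolane-2,3′-tricyclo[5.1.0.0(2,8)]octan]-5′-ol (racemic at C5′) | C[C@]12[C@@H]3[C@H]1[C@@H]3C(C)(C)C(O)CC25OCCO5 | intermediate
12 | 2′,6′,6′-trimethylspiro[1,3-dioxolane-2,3′-tricyclo[5.1.0.0(2,8)]octan]-5′-one (meso; C1 dioxolane, C3 ketone) | C[C@]12[C@@H]3[C@H]1[C@@H]3C(C)(C)C(=O)CC25OCCO5 | intermediate
13 | trimethyl(prop-1-yn-1-yl)silane | CC#C[Si](C)(C)C | starting material
14 | (3,3-difluoro-2-methylcycloprop-1-en-1-yl)trimethylsilane | CC1=C([Si](C)(C)C)C1(F)F | intermediate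
15 | 2-methyl-3-(trimethylsilyl)cycloprop-2-en-1-one | CC1=C([Si](C)(C)C)C1=O | intermediate
16 | tricyclic enone of the target skeleton: C1 1,3-dioxolane, C3=O, C7=O, C8–SiMe3, C8=C9–Me; cage configured as in the target | C14(OCCO4)CC(=O)C(C)(C)[C@@H]2[C@H]3C(=O)C([Si](C)(C)C)=C(C)[C@@H]2[C@]31C | intermediate
17 | as 16 with C8–H | C14(OCCO4)CC(=O)C(C)(C)[C@@H]2[C@H]3C(=O)C=C(C)[C@@H]2[C@]31C | intermediate
18 | (3R)-3,7-diol, C1 1,3-dioxolane, C8=C9 (C7 epimers) | C14(OCCO4)C[C@@H](O)C(C)(C)[C@@H]2[C@H]3C(O)C=C(C)[C@@H]2[C@]31C | intermediate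
19 | (3R)-3-hydroxy enone, C1 1,3-dioxolane | C14(OCCO4)C[C@@H](O)C(C)(C)[C@@H]2[C@H]3C(=O)C=C(C)[C@@H]2[C@]31C | intermediate
20 | (3R)-3-hydroxy-1,7-dione | O=C1C[C@@H](O)C(C)(C)[C@@H]2[C@H]3C(=O)C=C(C)[C@@H]2[C@]31C | intermediate
21 | (1R,3R)-1-hydroxy-3-(3-methylbutanoyloxy) enone | O[C@@H]1C[C@@H](OC(=O)CC(C)C)C(C)(C)[C@@H]2[C@H]3C(=O)C=C(C)[C@@H]2[C@]31C | intermediate
22 | target: (1R,3R) 1-(3-methylbut-2-enoate) 3-(3-methylbutanoate) of the tricyclic enone diol | CC(C)=CC(=O)O[C@@H]1C[C@@H](OC(=O)CC(C)C)C(C)(C)[C@@H]2[C@H]3C(=O)C=C(C)[C@@H]2[C@]31C | target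

**Count and risks**

Total steps: 17. Longest linear sequence: 15 (steps 1–8, then 11–17).

Steps most likely to fail:

1. Step 11 (new method). Rhodium may cleave the bicyclobutane by itself (isomerisation to dienes) before the rhodacycle captures it, C–C activation may start on the silicon side, or the bridgeheads may be taken without discrimination. Fallback with known chemistry, from 12 back to 19: the (S)-oxazaborolidine/borane reduction applied to meso ketone 12 gives (5′R)-2′,6′,6′-trimethylspiro[1,3-dioxolane-2,3′-tricyclo[5.1.0.0(2,8)]octan]-5′-ol F1. TBSOTf/2,6-lutidine converts it into its tert-butyldimethylsilyl ether F2. Bridgehead lithiation (s-BuLi, TMEDA, Et2O) and acylation with (Z)-3-bromo-N-methoxy-N-methylbut-2-enamide give, after chromatographic removal of the isomer acylated at the other bridgehead (a diastereomer because of C3), the bridgehead (Z)-3-bromobut-2-enoyl bicyclobutane F3. Bu3SnH/AIBN (benzene, 80 °C) generates the C9 vinyl radical, which adds to the distal bridgehead with opening of the central bond (strain-release radical addition to an acyl bicyclobutane) and gives the 3-O-silyl tricyclic enone F4. Bu4NF then returns 19. Absolute configuration here comes from the CBS step and the separation.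

2. Step 12. Fluoride may fail to break the vinylic C–Si bond cleanly, or the basic medium may degrade the diketone. Fallback from 16 to 17: ipso-iododesilylation with ICl (CH2Cl2, 0 °C) gives the 8-iodo enone F5; zinc dust in AcOH/EtOH removes iodine reductively.

3. Step 16. Hydride transfer from the hemiacetal across the seven-membered ring may be slow, so that aldehyde self-condensation, retro-aldol opening or acyl migration take over. Fallback from 19 to 21 (acylate first, reduce second): 3-methylbutanoic anhydride/DMAP gives the 3-isovalerate ketal F6; 1 M HCl/THF frees the C1 ketone as keto ester F7; the (S)-oxazaborolidine/borane reduction should set C1 (R) under reagent control (C7 is reduced too), giving diol ester F8; MnO2 restores the enone to give 21.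

**Further compounds**

F1 | step 11 | (5′R)-2′,6′,6′-trimethylspiro[1,3-dioxolane-2,3′-tricyclo[5.1.0.0(2,8)]octan]-5′-ol | C[C@]12[C@@H]3[C@H]1[C@@H]3C(C)(C)[C@H](O)CC25OCCO5
F2 | step 11 | tert-butyldimethylsilyl ether of F1 | C[C@]12[C@@H]3[C@H]1[C@@H]3C(C)(C)[C@H](O[Si](C)(C)C(C)(C)C)CC25OCCO5
F3 | step 11 | bridgehead (Z)-3-bromobut-2-enoyl bicyclobutane (acyl on the future C6) | C[C@]12[C@]3(C(=O)/C=C(\Br)C)[C@H]1[C@@H]3C(C)(C)[C@H](O[Si](C)(C)C(C)(C)C)CC25OCCO5
F4 | step 11 | 3-O-tert-butyldimethylsilyl ether of 19 | C14(OCCO4)C[C@@H](O[Si](C)(C)C(C)(C)C)C(C)(C)[C@@H]2[C@H]3C(=O)C=C(C)[C@@H]2[C@]31C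
F5 | step 12 | 8-iodo analogue of 17 | C14(OCCO4)CC(=O)C(C)(C)[C@@H]2[C@H]3C(=O)C(I)=C(C)[C@@H]2[C@]31C
F6 | step 16 | 3-(3-methylbutanoate) of 19 | C14(OCCO4)C[C@@H](OC(=O)CC(C)C)C(C)(C)[C@@H]2[C@H]3C(=O)C=C(C)[C@@H]2[C@]31C
F7 | step 16 | (3R)-3-(3-methylbutanoyloxy)-1,7-dione | O=C1C[C@@H](OC(=O)CC(C)C)C(C)(C)[C@@H]2[C@H]3C(=O)C=C(C)[C@@H]2[C@]31C
F8 | step 16 | (1R,3R)-1,7-diol 3-(3-methylbutanoate) (C7 epimers) | O[C@@H]1C[C@@H](OC(=O)CC(C)C)C(C)(C)[C@@H]2[C@H]3C(O)C=C(C)[C@@H]2[C@]31C
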